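**Plan**

1. Rings: A carries the methyl ester, B is the central ring, C is the dihydroxy ring; each is numbered from its carboxyl-bearing carbon C1. Retrosynthetic cuts, in order: the ester C(=O)–O bond between ring C and O4 of ring B; the C1–C2 and C5–C6 bonds of ring B; the ester bond between the ring-B carboxyl carbon and O4 of ring A; the C1–C2 and C5–C6 bonds of ring A.
2. Enabling feature: ring B is a benzoate with OMe at C2, oxygen at C4 and CH3 at C6, and its C1 carboxyl is the ester to O4 of ring A. C1, C6, the CH3 and the carboxyl therefore map onto an aryl but-2-ynoate, and C2–C5 onto 1,1-dimethoxy-3-(trimethylsilyloxy)buta-1,3-diene. Ring A has the same pattern.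
3. Forward: the diene is made first (three steps). Ring A arises by benzannulation of methyl but-2-ynoate, its 4-OH is esterified with but-2-ynoic acid, and ring B arises by a second benzannulation on that aryl ynoate.
4. Ring C is attached, not built: bis-benzylated orsellinic acid is esterified to the new 4-OH of ring B, and hydrogenolysis removes the benzyl ethers.
5. Stereochemistry: the target has no stereocentre and no stereogenic double bond. Only regiochemistry matters, and it follows from pairing the diene CH2 terminus with the alkynoate β-carbon.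

Key step: step 6

Remark: the target is achiral, so the demand for a single enantiomer is met by the correct constitution alone.

**Route**

Step 1
Reactants: 1 acetyl chloride; 2 1,1-dichloroethene
Product: 4 4,4-dichlorobut-3-en-2-one, via 4,4,4-trichlorobutan-2-one 3 (not isolated)
Conditions: AlCl3 (1.1 equiv), CH2Cl2, 0 °C → rt; ice/aq. HCl; steam distillation (–HCl)
Reagents that add atoms: none
Why: Friedel–Crafts-type acylation of the alkene, in which the acylium ion adds to the CH2 terminus of 2, the chlorine-stabilised cation captures chloride, and the β-trichloromethyl ketone 3 loses HCl by E1cB elimination to give the conjugated dichlorovinyl ketone.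

Step 2
Reactants: 4 4,4-dichlorobut-3-en-2-one
Product: 5 4,4-dimethoxybut-3-en-2-one
Conditions: NaOMe (2.1 equiv), MeOH, 0 °C → rt; filtration, distillation under reduced pressure
Reagents that add atoms: sodium methoxide, [Na+].[O-]C
Why: Two successive addition–elimination reactions (vinylic nucleophilic substitution) of methoxide at the β-carbon of this vinylogous acid chloride should replace both chlorides and give the push–pull acyl ketene acetal.

Step 3
Reactants: 5 4,4-dimethoxybut-3-en-2-one
Product: 6 1,1-dimethoxy-3-(trimethylsilyloxy)buta-1,3-diene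
Conditions: TMSCl (1.3 equiv), Et3N (1.5 equiv), ZnCl2 (cat.), toluene, rt → 40 °C; filtration, distillation under reduced pressure
Reagents that add atoms: chlorotrimethylsilane, C[Si](C)(C)Cl
Why: Soft enolisation of the methyl ketone and O-silylation is the standard silyl enol ether formation used for 2-silyloxybutadienes, and it leaves the ketene acetal terminus untouched.

Step 4
Reactants: 6 1,1-dimethoxy-3-(trimethylsilyloxy)buta-1,3-diene; 7 methyl but-2-ynoate
Product: 10 methyl 4-hydroxy-2-methoxy-6-methylbenzoate, via cyclohexadiene cycloadduct 8 (not isolated), via aryl trimethylsilyl ether 9 (not isolated)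
Conditions: 6 (2 equiv), neat, sealed tube, 120 °C; then 1 M HCl, THF, rt
Reagents that add atoms: none
Why: Normal-electron-demand Diels–Alder reaction of the electron-rich diene with the acetylenic ester, the nucleophilic CH2 terminus bonding to the methyl-bearing β-carbon, followed by loss of methanol (aromatisation) and hydrolysis of the silyl ether, a known type of access to 6-alkyl-4-hydroxy-2-methoxybenzoates.

Step 5
Reactants: 10 methyl 4-hydroxy-2-methoxy-6-methylbenzoate; 11 but-2-ynoic acid
Product: 12 3-methoxy-4-(methoxycarbonyl)-5-methylphenyl but-2-ynoate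
Conditions: DCC (1.2 equiv), DMAP (0.05 equiv), CH2Cl2, 0 °C → rt
Reagents that add atoms: none
Why: Steglich esterification of an unhindered phenol with an unhindered ynoic acid, run cold with little DMAP so that the ynoate should not isomerise to the allenoate.

Step 6
Reactants: 12 3-methoxy-4-(methoxycarbonyl)-5-methylphenyl but-2-ynoate; 6 1,1-dimethoxy-3-(trimethylsilyloxy)buta-1,3-diene
Product: 15 3-methoxy-4-(methoxycarbonyl)-5-methylphenyl 4-hydroxy-2-methoxy-6-methylbenzoate, via cyclohexadiene cycloadduct 13 (not isolated), via A–B aryl trimethylsilyl ether 14 (not isolated)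
Conditions: 6 (2.5 equiv), toluene, sealed tube, 115 °C; then 1 M HCl, THF, 0 °C → rt
Reagents that add atoms: none
Why: Thermal normal-electron-demand Diels–Alder reaction in which the diene HOMO has its largest terminal coefficient at the CH2 carbon (raised by both the ketene acetal and the silyloxy group) and the ynoate LUMO at the methyl-bearing β-carbon, so an asynchronous concerted [4+2] joins the diene CH2 to the β-carbon and the acetal carbon to the α-carbon to give cyclohexa-1,4-diene 13. The closest known reaction type is the cycloaddition of 1,1-dialkoxy-3-silyloxybutadienes with acetylenic esters to give 4-hydroxy-2-methoxybenzoates, as used on the methyl ester in step 4. Ring B is closed by an intermolecular [4+2] cycloaddition that forms its C1–C2 and C5–C6 bonds in the same step. Adduct 13 should then aromatise by 1,4-elimination of methanol (OMe from the acetal carbon C2, H from the C5 methylene) to silyl ether 14, which the acidic work-up cleaves to phenol 15. No stereocentre is created. The step needs regioselectivity (OMe at C2, OH at C4, CH3 at C6) and chemoselectivity for the triple bond over the aryl ester carbonyl; the first is secured by the matched polarisation of the two partners, the second by the absence of Lewis acid or base, while the aryloxycarbonyl group lowers the alkyne LUMO relative to the methyl ester of step 4.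

Step 7
Reactants: 16 methyl orsellinate (methyl 2,4-dihydroxy-6-methylbenzoate)
Product: 17 methyl 2,4-bis(benzyloxy)-6-methylbenzoate
Conditions: BnBr (2.5 equiv), K2CO3 (3 equiv), DMF, 60 °C
Reagents that add atoms: benzyl bromide, BrCc1ccccc1
Why: Williamson ether synthesis, in which warm DMF with excess benzyl bromide should alkylate both the free 4-OH and the hydrogen-bonded 2-OH.

Step 8
Reactants: 17 methyl 2,4-bis(benzyloxy)-6-methylbenzoate
Product: 18 2,4-bis(benzyloxy)-6-methylbenzoic acid
Conditions: KOH (excess), DMSO–H2O, 90 °C; then aq. HCl to pH 2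
Reagents that add atoms: potassium hydroxide, [K+].[OH-]
Why: Saponification of the di-ortho-substituted methyl ester needs hot hydroxide in aqueous DMSO, conditions to which benzyl aryl ethers are inert.

Step 9
Reactants: 18 2,4-bis(benzyloxy)-6-methylbenzoic acid; 15 3-methoxy-4-(methoxycarbonyl)-5-methylphenyl 4-hydroxy-2-methoxy-6-methylbenzoate
Product: 20 3-methoxy-4-{[3-methoxy-4-(methoxycarbonyl)-5-methylphenoxy]carbonyl}-5-methylphenyl 2,4-bis(benzyloxy)-6-methylbenzoate, via mixed trifluoroacetic anhydride 19 (not isolated)
Conditions: TFAA (3 equiv), toluene, rt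
Reagents that add atoms: none
Why: Mixed-anhydride esterification, in which trifluoroacetic anhydride turns the hindered acid into acyl trifluoroacetate 19 (an acylium equivalent stabilised by the ortho and para alkoxy groups) that O-acylates the unhindered ring-B phenol under acidic conditions that spare the existing aryl ester, the standard way of closing depside ester bonds.

Step 10
Reactants: 20 3-methoxy-4-{[3-methoxy-4-(methoxycarbonyl)-5-methylphenoxy]carbonyl}-5-methylphenyl 2,4-bis(benzyloxy)-6-methylbenzoate
Product: 21 3-methoxy-4-{[3-methoxy-4-(methoxycarbonyl)-5-methylphenoxy]carbonyl}-5-methylphenyl 2,4-dihydroxy-6-methylbenzoate (target, CNP0514431.0)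
Conditions: H2 (1 atm), 10% Pd/C, EtOAc, rt
Reagents that add atoms: none
Why: Catalytic hydrogenolysis of the two benzyl aryl ethers under neutral conditions, which should leave the aryl and methyl esters intact and avoids any base that could cause depside transesterification.

**Compound list**

1 | acetyl chloride | CC(=O)Cl | starting material
2 | 1,1-dichloroethene | C=C(Cl)Cl | starting material
3 | 4,4,4-trichlorobutan-2-one | CC(=O)CC(Cl)(Cl)Cl | intermediate
4 | 4,4-dichlorobut-3-en-2-one | CC(=O)C=C(Cl)Cl | intermediate
5 | 4,4-dimethoxybut-3-en-2-one | CC(=O)C=C(OC)OC | intermediate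
6 | 1,1-dimethoxy-3-(trimethylsilyloxy)buta-1,3-diene | COC(OC)=CC(=C)O[Si](C)(C)C | intermediate
7 | methyl but-2-ynoate | CC#CC(=O)OC | starting material
8 | methyl 6,6-dimethoxy-2-methyl-4-(trimethylsilyloxy)cyclohexa-1,4-diene-1-carboxylate | COC(=O)C1=C(C)CC(O[Si](C)(C)C)=CC1(OC)OC | intermediate
9 | methyl 2-methoxy-6-methyl-4-(trimethylsilyloxy)benzoate | COC(=O)c1c(C)cc(O[Si](C)(C)C)cc1OC | intermediate
10 | methyl 4-hydroxy-2-methoxy-6-methylbenzoate | COC(=O)c1c(C)cc(O)cc1OC | intermediate
11 | but-2-ynoic acid | CC#CC(=O)O | starting material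
12 | 3-methoxy-4-(methoxycarbonyl)-5-methylphenyl but-2-ynoate | CC#CC(=O)Oc1cc(C)c(C(=O)OC)c(OC)c1 | intermediate
13 | 3-methoxy-4-(methoxycarbonyl)-5-methylphenyl 6,6-dimethoxy-2-methyl-4-(trimethylsilyloxy)cyclohexa-1,4-diene-1-carboxylate | COC(=O)c1c(C)cc(OC(=O)C2=C(C)CC(O[Si](C)(C)C)=CC2(OC)OC)cc1OC | intermediate
14 | 3-methoxy-4-(methoxycarbonyl)-5-methylphenyl 2-methoxy-6-methyl-4-(trimethylsilyloxy)benzoate | COC(=O)c1c(C)cc(OC(=O)c2c(C)cc(O[Si](C)(C)C)cc2OC)cc1OC | intermediate
15 | 3-methoxy-4-(methoxycarbonyl)-5-methylphenyl 4-hydroxy-2-methoxy-6-methylbenzoate | COC(=O)c1c(C)cc(OC(=O)c2c(C)cc(O)cc2OC)cc1OC | intermediate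
16 | methyl orsellinate (methyl 2,4-dihydroxy-6-methylbenzoate) | COC(=O)c1c(C)cc(O)cc1O | starting material
17 | methyl 2,4-bis(benzyloxy)-6-methylbenzoate | COC(=O)c1c(C)cc(OCc2ccccc2)cc1OCc1ccccc1 | intermediate
18 | 2,4-bis(benzyloxy)-6-methylbenzoic acid | Cc1cc(OCc2ccccc2)cc(OCc2ccccc2)c1C(=O)O | intermediate
19 | 2,4-bis(benzyloxy)-6-methylbenzoic trifluoroacetic anhydride | Cc1cc(OCc2ccccc2)cc(OCc2ccccc2)c1C(=O)OC(=O)C(F)(F)F | intermediate
20 | 3-methoxy-4-{[3-methoxy-4-(methoxycarbonyl)-5-methylphenoxy]carbonyl}-5-methylphenyl 2,4-bis(benzyloxy)-6-methylbenzoate | COC(=O)c1c(C)cc(OC(=O)c2c(C)cc(OC(=O)c3c(C)cc(OCc4ccccc4)cc3OCc3ccccc3)cc2OC)cc1OC | intermediate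
21 | 3-methoxy-4-{[3-methoxy-4-(methoxycarbonyl)-5-methylphenoxy]carbonyl}-5-methylphenyl 2,4-dihydroxy-6-methylbenzoate | COC(=O)c1c(C)cc(OC(=O)c2c(C)cc(OC(=O)c3c(C)cc(O)cc3O)cc2OC)cc1OC | target

**Step count**

Total: 10 steps. Longest linear sequence: 8 steps (steps 1, 2, 3, 4, 5, 6, 9, 10); steps 7 and 8 form the convergent ring-C branch. Diene 6 is prepared once and used in steps 4 and 6.

**Steps most likely to fail**

Step 6. The β-methyl ynoate may add too slowly, so that the diene decomposes or polymerises before the cycloaddition is complete, and the methanol released on aromatisation may cleave the activated aryl ester of unreacted 12. The fallback is a classical depside esterification that sets out from 10. Benzylation (BnBr, K2CO3, DMF) should give methyl 4-(benzyloxy)-2-methoxy-6-methylbenzoate F1, and hot KOH in aqueous DMSO should give 4-(benzyloxy)-2-methoxy-6-methylbenzoic acid F2. TFAA in toluene converts this acid into 4-(benzyloxy)-2-methoxy-6-methylbenzoic trifluoroacetic anhydride F3, which acylates a second portion of 10 to give 3-methoxy-4-(methoxycarbonyl)-5-methylphenyl 4-(benzyloxy)-2-methoxy-6-methylbenzoate F4. Hydrogenolysis over Pd/C then comes back to the route at 15.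

Step 4. The methyl ynoate is only weakly activated, so conversion may stay low while the diene is consumed by thermal decomposition. The fallback sets out from 16 and uses the different reactivity of its two hydroxyls. MOMCl with iPr2NEt in CH2Cl2 should alkylate only the 4-OH, which is not hydrogen-bonded, giving methyl 2-hydroxy-4-(methoxymethoxy)-6-methylbenzoate F5. MeI with K2CO3 in DMF then gives methyl 2-methoxy-4-(methoxymethoxy)-6-methylbenzoate F6, and HCl in MeOH removes the acetal and comes back to the route at 10.

Step 9. Acylation under the acidic conditions may be diverted into C-acylation of an electron-rich ring or into loss of the ortho benzyl ether, and steric hindrance at the acyl carbon may leave the coupling incomplete. The fallback sets out from 18 and replaces the acid-promoted in-situ activation by a pre-formed acyl chloride used under basic conditions. Oxalyl chloride with catalytic DMF in CH2Cl2 should give 2,4-bis(benzyloxy)-6-methylbenzoyl chloride F7, isolated by evaporation. Adding it to 15 with Et3N and catalytic DMAP in CH2Cl2 comes back to the route at 20.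

**Further compounds**

F1 | step 6 | methyl 4-(benzyloxy)-2-methoxy-6-methylbenzoate | COC(=O)c1c(C)cc(OCc2ccccc2)cc1OC
F2 | step 6 | 4-(benzyloxy)-2-methoxy-6-methylbenzoic acid | Cc1cc(OCc2ccccc2)cc(OC)c1C(=O)O
F3 | step 6 | 4-(benzyloxy)-2-methoxy-6-methylbenzoic trifluoroacetic anhydride | Cc1cc(OCc2ccccc2)cc(OC)c1C(=O)OC(=O)C(F)(F)F
F4 | step 6 | 3-methoxy-4-(methoxycarbonyl)-5-methylphenyl 4-(benzyloxy)-2-methoxy-6-methylbenzoate | COC(=O)c1c(C)cc(OC(=O)c2c(C)cc(OCc3ccccc3)cc2OC)cc1OC
F5 | step 4 | methyl 2-hydroxy-4-(methoxymethoxy)-6-methylbenzoate | COCOc1cc(C)c(C(=O)OC)c(O)c1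
F6 | step 4 | methyl 2-methoxy-4-(methoxymethoxy)-6-methylbenzoate | COCOc1cc(C)c(C(=O)OC)c(OC)c1
F7 | step 9 | 2,4-bis(benzyloxy)-6-methylbenzoyl chloride | Cc1cc(OCc2ccccc2)cc(OCc2ccccc2)c1C(=O)Cl
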